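**Retrosynthetic overview**
- Target ⇐ 14-O-silyl macrocycle ⇐ ring-closing metathesis at C9=C10; the ten-membered carbocycle is formed last.
- anti 1-OAc/3-OH pair ⇐ Evans–Tishchenko reduction (acetaldehyde) of the aldol from a C3 methyl ketone and 2-(silyloxymethyl)acrolein (C1–C2 bond).
- cis-Fused α-methylene lactone (formed first) ⇐ stereoinvertive C8–O closure of a tert-butyl ester onto the activated 8-OH.
- 6-O-(2-methylbutanoyl)/8-OH pair ⇐ Evans–Tishchenko reduction ((S)-2-methylbutanal) of the anti-aldol from a vinyl ketone and (Z)-3-methylpent-2-en-4-ynal (C6–C7 bond); the alkyne is the latent C3 ketone.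
- Building blocks: acrolein, tert-butyl 2-(bromomethyl)acrylate, (Z)-3-methylpent-2-en-4-yn-1-ol, (S)-2-methylbutan-1-ol, 2-methylidenepropane-1,3-diol, acetaldehyde.

Assumption: locants C1–C15 follow germacrane numbering (C1 acetate, C3 and C14 hydroxyls, C6 2-methylbutanoate, C8 lactone oxygen, C12 lactone carbonyl).
Assumption: the menthone-derived bromoborane of the first aldol (made separately by methylenation and hydroboration with BrBH2·SMe2, not counted as route steps) is the enantiomer that gives the configuration drawn for 8. The (+)-Ipc2BCl of the second aldol is taken to give the sense shown; if that sense is opposite, the enantiomeric reagent is used.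

**Step 1**
Reactants: 1 acrolein; 2 tert-butyl 2-(bromomethyl)prop-2-enoate
Product: 3 tert-butyl 4-hydroxy-2-methylidenehex-5-enoate (racemic)
Conditions: Zn dust, sat. aq NH4Cl, THF, 0 °C to rt
Reagents that add atoms: none
Why: Zinc-mediated Barbier allylation adds the allyl unit 1,2 to acrolein, the racemic carbinol centre is erased in step 2, and the tert-butyl ester does not lactonise.

**Step 2**
Reactants: 3 tert-butyl 4-hydroxy-2-methylidenehex-5-enoate
Product: 4 tert-butyl 2-methylidene-4-oxohex-5-enoate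
Conditions: Dess–Martin periodinane, pyridine, CH2Cl2, 0 °C; used crude
Reagents that add atoms: none
Why: Buffered Dess–Martin oxidation gives the vinyl ketone without conjugating the β,γ-alkene, leaving C7 as the only enolisable position.

**Step 3**
Reactants: 5 (2Z)-3-methylpent-2-en-4-yn-1-ol
Product: 6 (2Z)-3-methylpent-2-en-4-ynal
Conditions: MnO2, CH2Cl2, 0 °C, dark
Reagents that add atoms: none
Why: MnO2 allylic oxidation is neutral and heterogeneous, so the Z geometry that becomes the C4=C5 ring alkene is kept.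

**Step 4**
Reactants: 4 tert-butyl 2-methylidene-4-oxohex-5-enoate; 6 (2Z)-3-methylpent-2-en-4-ynal
Product: 8 tert-butyl (3R,4R,5Z)-4-hydroxy-6-methyl-2-methylidene-3-(prop-2-enoyl)oct-5-en-7-ynoate, via E-enol borinate 7 (not isolated)
Conditions: bis[(menthyl)methyl]bromoborane (one enantiomer, chosen for 8), Et3N, Et2O/CH2Cl2, −78 °C; then 6, −78 to −20 °C; H2O2, pH 7 buffer, MeOH, 0 °C
Reagents that add atoms: none
Why: Gennari–Paterson asymmetric boron aldol, in which the E-enol borinate 7 reacts through a chair Zimmerman–Traxler transition state to place 6-OH and the C7 acrylate branch anti while the menthone-derived ligands choose the aldehyde face, setting C6 (R) and C7 (R).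

**Step 5**
Reactants: 9 (2S)-2-methylbutan-1-ol
Product: 10 (2S)-2-methylbutanal
Conditions: TEMPO (cat.), PhI(OAc)2, CH2Cl2, 0 °C to rt; distilled solution used at once
Reagents that add atoms: none
Why: TEMPO/PhI(OAc)2 oxidation of a primary alcohol is neutral and does not epimerise the α-stereocentre.

**Step 6**
Reactants: 8 tert-butyl (3R,4R,5Z)-4-hydroxy-6-methyl-2-methylidene-3-(prop-2-enoyl)oct-5-en-7-ynoate; 10 (2S)-2-methylbutanal
Product: 11 tert-butyl (3S,4R,5Z)-3-[(1R)-1-hydroxyprop-2-en-1-yl]-6-methyl-2-methylidene-4-{[(2S)-2-methylbutanoyl]oxy}oct-5-en-7-ynoate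
Conditions: SmI2 (0.3 equiv, premixed with 10), THF, −10 °C
Reagents that add atoms: none
Why: Evans–Tishchenko reduction, in which the aldehyde carbon, tethered through O6 on trivalent samarium, delivers hydride intramolecularly through a six-membered chair to the C8 ketone, so the 6-O acyl C–O bond and a 1,3-anti C8 carbinol (8R) form together with complete site control.

**Step 7**
Reactants: 11 tert-butyl (3S,4R,5Z)-3-[(1R)-1-hydroxyprop-2-en-1-yl]-6-methyl-2-methylidene-4-{[(2S)-2-methylbutanoyl]oxy}oct-5-en-7-ynoate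
Product: 14 (1R,2Z)-1-[(2S,3S)-2-ethenyl-4-methylidene-5-oxooxolan-3-yl]-3-methylpent-2-en-4-yn-1-yl (2S)-2-methylbutanoate, via alkoxyphosphonium triflate 12 (not isolated), via tert-butoxyoxolenium triflate 13 (not isolated)
Conditions: Ph3PO (2.4 equiv), Tf2O (1.2 equiv), CH2Cl2, 0 °C; then 11, 2,6-di-tert-butyl-4-methylpyridine, −40 to 0 °C
Reagents that add atoms: none
Why: Proposed new method: (Ph3P)2O(OTf)2 turns the allylic 8-OH into alkoxyphosphonium 12, which has no nucleophilic counter-ion and no free acid (so no retentive acyloxyphosphonium or Fischer pathway), and the conjugated tert-butyl ester carbonyl oxygen displaces Ph3PO from the rear in a 5-exo-tet SN2 step to give 13, which loses 2-methylpropene to close the cis-fused lactone with inversion at C8 (8R to 8S); the closest known reactions are Hendrickson or Mitsunobu cyclodehydration of β-hydroxy amides to oxazolines with inversion and halolactonisation of tert-butyl esters.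

**Step 8**
Reactants: 14 (1R,2Z)-1-[(2S,3S)-2-ethenyl-4-methylidene-5-oxooxolan-3-yl]-3-methylpent-2-en-4-yn-1-yl (2S)-2-methylbutanoate
Product: 15 (1R,2Z)-1-[(2S,3S)-2-ethenyl-4-methylidene-5-oxooxolan-3-yl]-3-methyl-4-oxopent-2-en-1-yl (2S)-2-methylbutanoate
Conditions: (Ph3P)AuNTf2 (3 mol %), H2O, 1,4-dioxane, 45 °C
Reagents that add atoms: water, O
Why: Gold-catalysed Markovnikov hydration of the terminal alkyne of the conjugated enyne gives the C3 methyl ketone, and it is run only after O6 is acylated so the cis-γ-oxygen cannot cyclise to a furan.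

**Step 9**
Reactants: 16 2-methylidenepropane-1,3-diol
Product: 17 2-({[tert-butyl(dimethyl)silyl]oxy}methyl)prop-2-en-1-ol
Conditions: TBSCl (0.4 equiv), imidazole, THF, 0 °C; excess diol recovered
Reagents that add atoms: tert-butyl(chloro)dimethylsilane (TBSCl), CC(C)(C)[Si](C)(C)Cl
Why: Statistical monosilylation of a symmetrical diol used in excess gives the mono-TBS ether.

**Step 10**
Reactants: 17 2-({[tert-butyl(dimethyl)silyl]oxy}methyl)prop-2-en-1-ol
Product: 18 2-({[tert-butyl(dimethyl)silyl]oxy}methyl)prop-2-enal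
Conditions: MnO2, CH2Cl2, rt
Reagents that add atoms: none
Why: MnO2 allylic oxidation gives the 2-substituted acrolein without over-oxidation.

**Step 11**
Reactants: 15 (1R,2Z)-1-[(2S,3S)-2-ethenyl-4-methylidene-5-oxooxolan-3-yl]-3-methyl-4-oxopent-2-en-1-yl (2S)-2-methylbutanoate; 18 2-({[tert-butyl(dimethyl)silyl]oxy}methyl)prop-2-enal
Product: 20 (1R,2Z,6S)-7-({[tert-butyl(dimethyl)silyl]oxy}methyl)-1-[(2S,3S)-2-ethenyl-4-methylidene-5-oxooxolan-3-yl]-6-hydroxy-3-methyl-4-oxoocta-2,7-dien-1-yl (2S)-2-methylbutanoate, via boron enolate 19 (not isolated)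
Conditions: (+)-Ipc2BCl, Et3N, Et2O, −78 to 0 °C; then 18, −78 to −20 °C; H2O2, pH 7 buffer, MeOH, 0 °C
Reagents that add atoms: none
Why: Paterson Ipc2BCl aldol of a methyl ketone, in which the kinetically formed C2 boron enolate 19 adds to the Si face of aldehyde 18 under reagent control, setting C1 (S).

**Step 12**
Reactants: 20 (1R,2Z,6S)-7-({[tert-butyl(dimethyl)silyl]oxy}methyl)-1-[(2S,3S)-2-ethenyl-4-methylidene-5-oxooxolan-3-yl]-6-hydroxy-3-methyl-4-oxoocta-2,7-dien-1-yl (2S)-2-methylbutanoate; 21 acetaldehyde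
Product: 22 (1R,2Z,4S,6S)-6-(acetyloxy)-7-({[tert-butyl(dimethyl)silyl]oxy}methyl)-1-[(2S,3S)-2-ethenyl-4-methylidene-5-oxooxolan-3-yl]-4-hydroxy-3-methylocta-2,7-dien-1-yl (2S)-2-methylbutanoate
Conditions: SmI2 (0.3 equiv), THF, −10 °C
Reagents that add atoms: none
Why: Evans–Tishchenko reduction with acetaldehyde, in which intramolecular hydride delivery through O1 on trivalent samarium gives the 1,3-anti C3 carbinol (3S) and forms the 1-O-acetyl C–O bond in the same event.

**Step 13**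
Reactants: 22 (1R,2Z,4S,6S)-6-(acetyloxy)-7-({[tert-butyl(dimethyl)silyl]oxy}methyl)-1-[(2S,3S)-2-ethenyl-4-methylidene-5-oxooxolan-3-yl]-4-hydroxy-3-methylocta-2,7-dien-1-yl (2S)-2-methylbutanoate
Product: 23 (1S,3S,6R,7R,8S,4Z,9Z)-1-acetoxy-14-{[tert-butyl(dimethyl)silyl]oxy}-3-hydroxy-6-{[(2S)-2-methylbutanoyl]oxy}germacra-4,9,11(13)-trien-8,12-olide
Conditions: second-generation Hoveyda–Grubbs catalyst (H2IMes)Cl2Ru=CH(C6H4-2-OiPr) (10 mol %), 1,4-benzoquinone, toluene (1 mM), 80 °C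
Reagents that add atoms: none
Why: Ring-closing metathesis between the C8 vinyl group and the 1,1-disubstituted C10 alkene closes the ten-membered ring, where only the Z (ring-cis) trisubstituted alkene is accessible beside the existing Z alkene and the fused lactone.

**Step 14**
Reactants: 23 (1S,3S,6R,7R,8S,4Z,9Z)-1-acetoxy-14-{[tert-butyl(dimethyl)silyl]oxy}-3-hydroxy-6-{[(2S)-2-methylbutanoyl]oxy}germacra-4,9,11(13)-trien-8,12-olide
Product: 24 (1S,3S,6R,7R,8S,4Z,9Z)-1-acetoxy-3,14-dihydroxy-6-{[(2S)-2-methylbutanoyl]oxy}germacra-4,9,11(13)-trien-8,12-olide (CNP0217661.3)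
Conditions: HF·pyridine, pyridine, THF, 0 °C
Reagents that add atoms: none
Why: Buffered fluoride desilylation removes the primary TBS ether without acyl migration or attack on the α-methylene lactone.

**Compound list**
1 | acrolein | C=CC=O | starting material
2 | tert-butyl 2-(bromomethyl)prop-2-enoate | C=C(CBr)C(=O)OC(C)(C)C | starting material
3 | tert-butyl 4-hydroxy-2-methylidenehex-5-enoate (racemic) | C=CC(O)CC(=C)C(=O)OC(C)(C)C | intermediate
4 | tert-butyl 2-methylidene-4-oxohex-5-enoate | C=CC(=O)CC(=C)C(=O)OC(C)(C)C | intermediate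
5 | (2Z)-3-methylpent-2-en-4-yn-1-ol | C#C/C(C)=C\CO | starting material
6 | (2Z)-3-methylpent-2-en-4-ynal | C#C/C(C)=C\C=O | intermediate
7 | E-enol borinate of 4 with two (menthyl)methyl groups on boron (hand of the ligands not drawn) | C=CC(/OB(CC1CC(C)CCC1C(C)C)CC1CC(C)CCC1C(C)C)=C\C(=C)C(=O)OC(C)(C)C | intermediate
8 | tert-butyl (3R,4R,5Z)-4-hydroxy-6-methyl-2-methylidene-3-(prop-2-enoyl)oct-5-en-7-ynoate | C=CC(=O)[C@H](C(=C)C(=O)OC(C)(C)C)[C@H](O)/C=C(C)\C#C | intermediate
9 | (2S)-2-methylbutan-1-ol | CC[C@H](C)CO | starting material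
10 | (2S)-2-methylbutanal | CC[C@H](C)C=O | intermediate
11 | tert-butyl (3S,4R,5Z)-3-[(1R)-1-hydroxyprop-2-en-1-yl]-6-methyl-2-methylidene-4-{[(2S)-2-methylbutanoyl]oxy}oct-5-en-7-ynoate | C=C[C@@H](O)[C@H](C(=C)C(=O)OC(C)(C)C)[C@H](OC(=O)[C@@H](C)CC)/C=C(C)\C#C | intermediate
12 | alkoxy(triphenyl)phosphonium triflate of 11 (O8–PPh3, C8 configuration unchanged) | C=C[C@@H](O[P+](c1ccccc1)(c1ccccc1)c1ccccc1)[C@H](C(=C)C(=O)OC(C)(C)C)[C@H](OC(=O)[C@@H](C)CC)/C=C(C)\C#C.[O-]S(=O)(=O)C(F)(F)F | intermediate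
13 | 2-tert-butoxyoxolenium triflate (O-alkylated ester, C8 inverted) | C=C1C(OC(C)(C)C)=[O+][C@@H](C=C)[C@H]1[C@H](OC(=O)[C@@H](C)CC)/C=C(C)\C#C.[O-]S(=O)(=O)C(F)(F)F | intermediate
14 | (1R,2Z)-1-[(2S,3S)-2-ethenyl-4-methylidene-5-oxooxolan-3-yl]-3-methylpent-2-en-4-yn-1-yl (2S)-2-methylbutanoate | C=C1C(=O)O[C@@H](C=C)[C@H]1[C@H](OC(=O)[C@@H](C)CC)/C=C(C)\C#C | intermediate
15 | (1R,2Z)-1-[(2S,3S)-2-ethenyl-4-methylidene-5-oxooxolan-3-yl]-3-methyl-4-oxopent-2-en-1-yl (2S)-2-methylbutanoate | C=C1C(=O)O[C@@H](C=C)[C@H]1[C@H](OC(=O)[C@@H](C)CC)/C=C(C)\C(C)=O | intermediate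
16 | 2-methylidenepropane-1,3-diol | C=C(CO)CO | starting material
17 | 2-({[tert-butyl(dimethyl)silyl]oxy}methyl)prop-2-en-1-ol | C=C(CO)CO[Si](C)(C)C(C)(C)C | intermediate
18 | 2-({[tert-butyl(dimethyl)silyl]oxy}methyl)prop-2-enal | C=C(C=O)CO[Si](C)(C)C(C)(C)C | intermediate
19 | diisopinocampheylboron enolate of 15 (O3–B, C2=C3) | C=C1C(=O)O[C@@H](C=C)[C@H]1[C@H](OC(=O)[C@@H](C)CC)/C=C(C)\C(=C)OB([C@H]1C[C@H]2C[C@@H]([C@@H]1C)C2(C)C)[C@H]1C[C@H]2C[C@@H]([C@@H]1C)C2(C)C | intermediate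
20 | (1R,2Z,6S)-7-({[tert-butyl(dimethyl)silyl]oxy}methyl)-1-[(2S,3S)-2-ethenyl-4-methylidene-5-oxooxolan-3-yl]-6-hydroxy-3-methyl-4-oxoocta-2,7-dien-1-yl (2S)-2-methylbutanoate | C=C1C(=O)O[C@@H](C=C)[C@H]1[C@H](OC(=O)[C@@H](C)CC)/C=C(C)\C(=O)C[C@H](O)C(=C)CO[Si](C)(C)C(C)(C)C | intermediate
21 | acetaldehyde | CC=O | starting material
22 | (1R,2Z,4S,6S)-6-(acetyloxy)-7-({[tert-butyl(dimethyl)silyl]oxy}methyl)-1-[(2S,3S)-2-ethenyl-4-methylidene-5-oxooxolan-3-yl]-4-hydroxy-3-methylocta-2,7-dien-1-yl (2S)-2-methylbutanoate | C=C1C(=O)O[C@@H](C=C)[C@H]1[C@H](OC(=O)[C@@H](C)CC)/C=C(C)\[C@@H](O)C[C@H](OC(C)=O)C(=C)CO[Si](C)(C)C(C)(C)C | intermediate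
23 | (1S,3S,6R,7R,8S,4Z,9Z)-1-acetoxy-14-{[tert-butyl(dimethyl)silyl]oxy}-3-hydroxy-6-{[(2S)-2-methylbutanoyl]oxy}germacra-4,9,11(13)-trien-8,12-olide | C=C1C(=O)O[C@H]2/C=C(/CO[Si](C)(C)C(C)(C)C)[C@@H](OC(C)=O)C[C@H](O)/C(C)=C\[C@@H](OC(=O)[C@@H](C)CC)[C@@H]12 | intermediate
24 | (1S,3S,6R,7R,8S,4Z,9Z)-1-acetoxy-3,14-dihydroxy-6-{[(2S)-2-methylbutanoyl]oxy}germacra-4,9,11(13)-trien-8,12-olide (CNP0217661.3) | C=C1C(=O)O[C@H]2/C=C(/CO)[C@@H](OC(C)=O)C[C@H](O)/C(C)=C\[C@@H](OC(=O)[C@@H](C)CC)[C@@H]12 | target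

**Step count and risks**

Total step count: 14. Longest linear sequence: 10 (steps 1, 2, 4, 6, 7, 8, 11, 12, 13, 14).

Most likely to fail, first: step 7, the proposed new lactonisation. The allylic alkoxyphosphonium 12 may ionise (SN1, loss of stereospecificity, trans-lactone) or eliminate to a diene before the ester captures it. The fallback uses known chemistry and sets out from 11. A Mitsunobu inversion with 4-nitrobenzoic acid (PPh3, DIAD, THF, 0 °C) gives the inverted ester tert-butyl (3S,4R,5Z)-6-methyl-2-methylidene-4-{[(2S)-2-methylbutanoyl]oxy}-3-[(1S)-1-(4-nitrobenzoyloxy)prop-2-en-1-yl]oct-5-en-7-ynoate F1. K2CO3 in MeOH at 0 °C removes only the activated nitrobenzoate and gives the (1S)-alcohol tert-butyl (3S,4R,5Z)-3-[(1S)-1-hydroxyprop-2-en-1-yl]-6-methyl-2-methylidene-4-{[(2S)-2-methylbutanoyl]oxy}oct-5-en-7-ynoate F2. CF3CO2H in CH2Cl2 then cleaves the tert-butyl ester and the γ-hydroxy acid closes with retention, coming back to the route at 14.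

Second: step 4, the asymmetric anti-aldol. Vinyl ketone 4 is labile (polymerisation, conjugation of the β,γ-alkene) and the chiral bromoborane has not been used on such a ketone; any minor enantiomer that does form becomes a diastereomeric ester in step 6 and is removed there. The fallback sets out from 4 and 6 and replaces reagent control by a classical resolution. Cy2BCl and Et3N give the racemic anti-aldol, that is 8 together with its enantiomer tert-butyl (3S,4S,5Z)-4-hydroxy-6-methyl-2-methylidene-3-(prop-2-enoyl)oct-5-en-7-ynoate F3. The Evans–Tishchenko reaction with enantiopure 10 then converts the pair into 11 and the diastereomer tert-butyl (3R,4S,5Z)-3-[(1S)-1-hydroxyprop-2-en-1-yl]-6-methyl-2-methylidene-4-{[(2S)-2-methylbutanoyl]oxy}oct-5-en-7-ynoate F4, which is separated by chromatography; the route is rejoined at 11.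

Third: step 13, the ring-closing metathesis. The 1,1-disubstituted C10 alkene is flanked by an acetate and a silyloxymethyl group and may not engage, leading to oligomers. The fallback sets out from 20 and closes the ring one stage earlier, where the free allylic 1-OH accelerates metathesis and C3 is still sp2. Metathesis of 20 with the same catalyst gives the macrocyclic β-hydroxy enone (1S,6R,7R,8S,4Z,9Z)-14-{[tert-butyl(dimethyl)silyl]oxy}-1-hydroxy-6-{[(2S)-2-methylbutanoyl]oxy}-3-oxogermacra-4,9,11(13)-trien-8,12-olide F5. The Evans–Tishchenko reaction with 21 is then run on the ring, where hydride delivery is still governed by the local O1/C3 ketone pair, coming back to the route at 23.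

**Further compounds**
F1 | step 7 | tert-butyl (3S,4R,5Z)-6-methyl-2-methylidene-4-{[(2S)-2-methylbutanoyl]oxy}-3-[(1S)-1-(4-nitrobenzoyloxy)prop-2-en-1-yl]oct-5-en-7-ynoate | C=C[C@H](OC(=O)c1ccc(cc1)[N+](=O)[O-])[C@H](C(=C)C(=O)OC(C)(C)C)[C@H](OC(=O)[C@@H](C)CC)/C=C(C)\C#C
F2 | step 7 | tert-butyl (3S,4R,5Z)-3-[(1S)-1-hydroxyprop-2-en-1-yl]-6-methyl-2-methylidene-4-{[(2S)-2-methylbutanoyl]oxy}oct-5-en-7-ynoate | C=C[C@H](O)[C@H](C(=C)C(=O)OC(C)(C)C)[C@H](OC(=O)[C@@H](C)CC)/C=C(C)\C#C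
F3 | step 4 | tert-butyl (3S,4S,5Z)-4-hydroxy-6-methyl-2-methylidene-3-(prop-2-enoyl)oct-5-en-7-ynoate | C=CC(=O)[C@@H](C(=C)C(=O)OC(C)(C)C)[C@@H](O)/C=C(C)\C#C
F4 | step 4 | tert-butyl (3R,4S,5Z)-3-[(1S)-1-hydroxyprop-2-en-1-yl]-6-methyl-2-methylidene-4-{[(2S)-2-methylbutanoyl]oxy}oct-5-en-7-ynoate | C=C[C@H](O)[C@@H](C(=C)C(=O)OC(C)(C)C)[C@@H](OC(=O)[C@@H](C)CC)/C=C(C)\C#C
F5 | step 13 | (1S,6R,7R,8S,4Z,9Z)-14-{[tert-butyl(dimethyl)silyl]oxy}-1-hydroxy-6-{[(2S)-2-methylbutanoyl]oxy}-3-oxogermacra-4,9,11(13)-trien-8,12-olide | C=C1C(=O)O[C@H]2/C=C(/CO[Si](C)(C)C(C)(C)C)[C@@H](O)CC(=O)/C(C)=C\[C@@H](OC(=O)[C@@H](C)CC)[C@@H]12
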